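**Retrosynthetic overview**
1. Target 8 ⇒ O-benzyl-(S)-[10]-gingerol 6: the acetate goes on last but one, the benzyl group comes off last.
2. Key disconnection: aryl–C1 bond. C1 is β to the C3 ketone, so it is used as a nucleophilic ketone homoenolate (β-acyl carbanion) and joined to aryl bromide 4.
3. The homoenolate is released by Pd-mediated ring opening of 1-substituted cyclopropanol 3, made by Kulinkovich reaction of β-hydroxy ester 2 (EtMgBr supplies C1 and C2).
4. The only stereocentre (C5, S) comes from Noyori hydrogenation of β-keto ester 1.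
5. Rings: the arene is bought; the only ring formed is the cyclopropane (step 2), and it is opened again in step 3.

Assumption: methyl 3-oxododecanoate and 1-(benzyloxy)-4-bromo-2-methoxybenzene are taken as catalogue chemicals. Numbering follows the tetradecan-3-one chain (C1 benzylic, C3 ketone, C5 acetoxy carbon).

**Step 1**
Reactants: 1 methyl 3-oxododecanoate
Product: 2 methyl (S)-3-hydroxydodecanoate
Conditions: H2 (50 atm), [RuCl2((S)-BINAP)] (0.2 mol %), MeOH, 50 °C
Reagents that add atoms: none
Why: Noyori asymmetric hydrogenation of a β-keto ester, in which the ester-chelated ketone is reduced on the face dictated by (S)-BINAP, setting C3 as (S) (mirror of the (R)-BINAP → (R)-3-hydroxyalkanoate sense), typically ≥98% ee.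

**Step 2**
Reactants: 2 methyl (S)-3-hydroxydodecanoate
Product: 3 (S)-1-(2-hydroxyundecyl)cyclopropan-1-ol
Conditions: EtMgBr (4 equiv, slow addition), Ti(OiPr)4 (0.3 equiv), THF, 0 °C → rt; aq NH4Cl
Reagents that add atoms: ethylmagnesium bromide, CC[Mg]Br
Why: Kulinkovich cyclopropanation, in which one equivalent of EtMgBr deprotonates the free OH and the titanacyclopropane formed catalytically from Ti(OiPr)4 and EtMgBr adds twice to the ester carbonyl as a 1,2-dicarbanion, leaving the carbinol stereocentre untouched.

**Step 3**
Reactants: 3 (S)-1-(2-hydroxyundecyl)cyclopropan-1-ol; 4 1-(benzyloxy)-4-bromo-2-methoxybenzene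
Product: 6 (S)-1-[4-(benzyloxy)-3-methoxyphenyl]-5-hydroxytetradecan-3-one, via arylpalladium(II) homoenolate 5 (not isolated)
Conditions: Pd(OAc)2 (5 mol %), XPhos (10 mol %), Cs2CO3 (2 equiv), degassed PhMe, 80 °C; 3 in 1.2 equiv, 4 limiting
Reagents that add atoms: none
Why: Palladium-catalysed ring-opening cross-coupling of a cyclopropanol with an aryl bromide, in which oxidative addition of 4, Pd(II) cyclopropoxide formation and strain-driven β-carbon elimination give homoenolate 5 (nucleophilic β-carbon of the ketone), whose reductive elimination joins two carbons that are both electrophilic in normal polarity; the C5 stereocentre is a spectator.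

**Step 4**
Reactants: 6 (S)-1-[4-(benzyloxy)-3-methoxyphenyl]-5-hydroxytetradecan-3-one
Product: 7 (S)-1-[4-(benzyloxy)-3-methoxyphenyl]-3-oxotetradecan-5-yl acetate
Conditions: Ac2O (1.5 equiv), pyridine, DMAP (5 mol %), CH2Cl2, 0 °C; cold aq NH4Cl work-up
Reagents that add atoms: acetic anhydride, CC(=O)OC(C)=O
Why: DMAP-catalysed O-acylation of the only free hydroxyl, run cold and briefly so the elimination-prone β-acetoxy ketone survives, with retention at C5 because the C–O bond is not broken.

**Step 5**
Reactants: 7 (S)-1-[4-(benzyloxy)-3-methoxyphenyl]-3-oxotetradecan-5-yl acetate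
Product: 8 (S)-1-(4-hydroxy-3-methoxyphenyl)-3-oxotetradecan-5-yl acetate
Conditions: H2 (1 atm), 10% Pd/C, EtOAc, rt
Reagents that add atoms: none
Why: Heterogeneous hydrogenolysis of the aryl benzyl ether under neutral conditions, which leaves the aliphatic ketone, the secondary acetate and the stereocentre untouched.

**Compound list**
1 | methyl 3-oxododecanoate | CCCCCCCCCC(=O)CC(=O)OC | starting material
2 | methyl (S)-3-hydroxydodecanoate | CCCCCCCCC[C@H](O)CC(=O)OC | intermediate
3 | (S)-1-(2-hydroxyundecyl)cyclopropan-1-ol | CCCCCCCCC[C@H](O)CC1(O)CC1 | intermediate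
4 | 1-(benzyloxy)-4-bromo-2-methoxybenzene | COc1cc(Br)ccc1OCc1ccccc1 | starting material
5 | arylpalladium(II) homoenolate: [4-(benzyloxy)-3-methoxyphenyl][(S)-5-hydroxy-3-oxotetradecyl]palladium (XPhos ligand not drawn) | CCCCCCCCC[C@H](O)CC(=O)CC[Pd]c1ccc(OCc2ccccc2)c(OC)c1 | intermediate
6 | (S)-1-[4-(benzyloxy)-3-methoxyphenyl]-5-hydroxytetradecan-3-one | CCCCCCCCC[C@H](O)CC(=O)CCc1ccc(OCc2ccccc2)c(OC)c1 | intermediate
7 | (S)-1-[4-(benzyloxy)-3-methoxyphenyl]-3-oxotetradecan-5-yl acetate | CCCCCCCCC[C@@H](CC(=O)CCc1ccc(OCc2ccccc2)c(OC)c1)OC(C)=O | intermediate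
8 | (S)-1-(4-hydroxy-3-methoxyphenyl)-3-oxotetradecan-5-yl acetate | CCCCCCCCC[C@@H](CC(=O)CCc1ccc(O)c(OC)c1)OC(C)=O | target

**Totals**
Total step count: 5. Longest linear sequence: 5 steps (1 → 2 → 3 → 6 → 7 → 8); 4 enters at step 3.

**Three steps most likely to fail**

Step 3 (highest risk). The palladium homoenolate can undergo β-hydride elimination to the vinyl ketone. The free C5 carbinol can also be oxidised by the aryl-palladium species, and the β-hydroxy ketone product can undergo retro-aldol cleavage or dehydration with Cs2CO3 at 80 °C, which would also erode the stereocentre. The fallback masks the carbinol before the coupling and sets out from 3. TBSCl, imidazole, DMF, 0 °C silylates only the secondary hydroxyl and gives (S)-1-{2-[(tert-butyldimethylsilyl)oxy]undecyl}cyclopropan-1-ol F1. The same Pd/XPhos coupling with 4 then gives (S)-1-[4-(benzyloxy)-3-methoxyphenyl]-5-[(tert-butyldimethylsilyl)oxy]tetradecan-3-one F2, which cannot be oxidised or cleaved by retro-aldol. HF·pyridine in THF at 0 °C removes the silyl group and the sequence comes back to the route at 6.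

Step 2. The unprotected β-hydroxy ester forms a magnesium/titanium β-alkoxide that may sequester the titanium catalyst or divert the ester, giving low conversion. The fallback protects first and sets out from 2. TESCl, imidazole, CH2Cl2 gives methyl (S)-3-[(triethylsilyl)oxy]dodecanoate F3. A standard Kulinkovich reaction on this ester (EtMgBr 2.5 equiv, Ti(OiPr)4 0.2 equiv, THF) gives (S)-1-{2-[(triethylsilyl)oxy]undecyl}cyclopropan-1-ol F4. TBAF in THF at 0 °C cleaves the silyl ether and the sequence comes back to the route at 3.

Step 4. The β-acetoxy ketone can lose acetic acid by E1cB under pyridine/DMAP to give the conjugated enone (shogaol-type product). The fallback installs the acetate before the ketone exists and sets out from 3. Ac2O (1.05 equiv), pyridine, CH2Cl2, 0 °C without DMAP acetylates the secondary hydroxyl faster than the tertiary cyclopropanol and gives (S)-1-(1-hydroxycyclopropyl)undecan-2-yl acetate F5. Ring-opening arylation of this compound with 4 under a milder base (Pd(OAc)2, XPhos, K3PO4, PhMe, 50 °C) gives the acetoxy ketone directly, coming back to the route at 7 and bypassing steps 3 and 4. This fallback carries the same elimination risk into the coupling, so it is only worth trying at the lower temperature.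

**Further compounds**
F1 | step 3 | (S)-1-{2-[(tert-butyldimethylsilyl)oxy]undecyl}cyclopropan-1-ol | CCCCCCCCC[C@H](O[Si](C)(C)C(C)(C)C)CC1(O)CC1
F2 | step 3 | (S)-1-[4-(benzyloxy)-3-methoxyphenyl]-5-[(tert-butyldimethylsilyl)oxy]tetradecan-3-one | CCCCCCCCC[C@H](O[Si](C)(C)C(C)(C)C)CC(=O)CCc1ccc(OCc2ccccc2)c(OC)c1
F3 | step 2 | methyl (S)-3-[(triethylsilyl)oxy]dodecanoate | CCCCCCCCC[C@H](O[Si](CC)(CC)CC)CC(=O)OC
F4 | step 2 | (S)-1-{2-[(triethylsilyl)oxy]undecyl}cyclopropan-1-ol | CCCCCCCCC[C@H](O[Si](CC)(CC)CC)CC1(O)CC1
F5 | step 4 | (S)-1-(1-hydroxycyclopropyl)undecan-2-yl acetate | CCCCCCCCC[C@@H](CC1(O)CC1)OC(C)=O
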